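**Plan**

Ring A is numbered C1 (C=O), C2 (C–N), C3 (=CH), C4 (C–OH), C5 and C6 (oxirane carbons); the chain on C4 is C1′–C7′.

1. The retrosynthesis cuts C2′–C3′ (Stille), the upper amide N–CO bond, the two oxirane C–O bonds (back to C5=C6 of a p-quinol), the ring bond C4–C5, then C4–C1′ (acetylide plus lactone) and C1–C6/C1–C5 (cyclopropanol from a lactone).
2. Enabling feature: in ring A, C5 lies β to the C1 ketone (C1–C6–C5) and C4 is a ketone-derived carbinol. The carbocycle is therefore the internal homoaldol adduct of a C1-ketone homoenolate and a C4 ynone, and the homoenolate is stored as a 1-substituted cyclopropanol (C1, C5, C6) whose strain drives C4–C5 formation.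
3. Forward order: D-homoserine lactone, then cyclopropanol, spirolactone (temporary ring), ynone, ring A by strain-release closure, acyl exchange on N, double dehydrogenation to the p-quinol, oxirane, and last the lower chain by hydrostannylation and Stille coupling.
4. Stereochemistry: C2 is bought (D-homoserine) and relays to C4 in the ring closure (N and O cis), then is erased. The C4 hydroxyl directs the epoxidation syn and sets C5 and C6 in one event.
5. Alkene geometry comes from Horner–Wadsworth–Emmons olefination (E), syn-hydrostannylation (E) and a stereoretentive Stille coupling.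

Key step: step 4

Remark: hydroxy ynone 4 is expected to equilibrate with its five-membered cyclic hemiketal; both tautomers give the same zinc alkoxide in step 4.
Remark: the D-lactone is chosen because the chair model for step 4 places N and O cis; C2 of 14 may epimerize without consequence, since it becomes sp2 in step 9.

**Route**

Step 1
Reactants: 1 tert-butyl N-[(3R)-2-oxooxolan-3-yl]carbamate (N-Boc-D-homoserine lactone)
Product: 2 tert-butyl N-[(1R)-3-hydroxy-1-(1-hydroxycyclopropyl)propyl]carbamate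
Conditions: EtMgBr (4.5 equiv), Ti(OiPr)4 (30 mol %), THF, 0 °C to rt; then H2O
Reagents that add atoms: ethylmagnesium bromide, CC[Mg]Br
Why: Kulinkovich cyclopropanation of a lactone: the titanacyclopropane from Ti(OiPr)4 and EtMgBr acts as a 1,2-dicarbanion on the lactone carbonyl and should give the 1-substituted cyclopropanol with release of the primary alcohol, while the first-formed magnesium carbamate shields C2–H from enolization so the bought stereocentre is kept.

Step 2
Reactants: 2 tert-butyl N-[(1R)-3-hydroxy-1-(1-hydroxycyclopropyl)propyl]carbamate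
Product: 3 tert-butyl N-[(7R)-5-oxo-4-oxaspiro[2.4]heptan-7-yl]carbamate
Conditions: Pr4N[RuO4] (5 mol %), N-methylmorpholine N-oxide (3 equiv), 4 Å molecular sieves, CH2Cl2, rt
Reagents that add atoms: none
Why: Ley–Griffith oxidation: the primary alcohol is oxidized to the aldehyde, which the tertiary cyclopropanol captures as a lactol that is oxidized on to the γ-lactone; the tertiary alcohol itself cannot be oxidized.

Step 3
Reactants: 3 tert-butyl N-[(7R)-5-oxo-4-oxaspiro[2.4]heptan-7-yl]carbamate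
Product: 4 tert-butyl N-[(1R)-1-(1-hydroxycyclopropyl)-3-oxo-5-(trimethylsilyl)pent-4-yn-1-yl]carbamate
Conditions: HC≡C–SiMe3 (2.4 equiv), n-BuLi (2.3 equiv), THF, −78 °C; add 3, −78 °C; AcOH quench
Reagents that add atoms: trimethylsilylacetylene, C#C[Si](C)(C)C
Why: Addition of an alkynyllithium to a γ-lactone stops at the tetrahedral lithium hemiketal (as in alkynyl lactol formation from sugar lactones), so protonation should give the C4 ynone and free the cyclopropanol; the first equivalent of acetylide only deprotonates the carbamate.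

Step 4
Reactants: 4 tert-butyl N-[(1R)-1-(1-hydroxycyclopropyl)-3-oxo-5-(trimethylsilyl)pent-4-yn-1-yl]carbamate
Product: 7 tert-butyl N-[(1R,5R)-5-hydroxy-2-oxo-5-[2-(trimethylsilyl)ethynyl]cyclohexyl]carbamate, via ethylzinc cyclopropoxide 5 (not isolated), via zinc homoenolate 6 (not isolated)
Conditions: Et2Zn (2.2 equiv), 2,2′-bipyridine (1.1 equiv), THF, 0 to 40 °C; aq AcOH quench
Reagents that add atoms: none
Why: Proposed new method: Et2Zn deprotonates the cyclopropanol (or its hemiketal tautomer) to the ethylzinc cyclopropoxide 5; cleavage of the strained C1–C5 bond (about 27 kcal/mol released) gives the carbonyl-chelated β-zincio ketone 6, whose C5–Zn bond adds 1,2 to the ynone carbonyl C4 through a chair six-membered transition state. The closest known reaction types are the Et2Zn-induced opening of tertiary cyclopropanols to zinc homoenolates that are C-acylated or add to enones, and the homoaldol addition of titanium ester homoenolates to ketones. Ring A closes in the 6-exo-trig mode at the carbonyl. The new stereocentre C4 is controlled by the C2 carbamate, which sits equatorial in the chair; the zinc-bound oxygen takes the other equatorial site and the slim alkynyl group the axial one, so N and O should end up cis, an arrangement that a zinc bridge or hydrogen bond between carbamate and alkoxide also favours. The step needs 1,2- over 1,4-addition (six- against eight-membered ring, silyl-capped alkyne terminus) and C–C bond formation faster than enolization of the homoenolate, which the carbamate next to C2 disfavours.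

Step 5
Reactants: 8 (E)-4-methylpent-2-enal; 9 triethyl 4-phosphonocrotonate [ethyl (E)-4-(diethoxyphosphoryl)but-2-enoate]
Product: 10 ethyl (2E,4E,6E)-8-methylnona-2,4,6-trienoate
Conditions: LiHMDS (1.05 equiv), THF, −78 to 0 °C
Reagents that add atoms: none
Why: Vinylogous Horner–Wadsworth–Emmons olefination: the stabilized phosphonate anion should give the new alkene E through reversible oxaphosphetane formation, and the two existing E alkenes are untouched.

Step 6
Reactants: 10 ethyl (2E,4E,6E)-8-methylnona-2,4,6-trienoate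
Product: 11 (2E,4E,6E)-8-methylnona-2,4,6-trienoic acid
Conditions: LiOH, THF/H2O, rt; then 1 M HCl
Reagents that add atoms: lithium hydroxide, [Li+].[OH-]
Why: Saponification of the ethyl ester; the triene is inert to hydroxide at room temperature.

Step 7
Reactants: 11 (2E,4E,6E)-8-methylnona-2,4,6-trienoic acid
Product: 12 (2E,4E,6E)-8-methylnona-2,4,6-trienoyl chloride
Conditions: (COCl)2 (1.2 equiv), DMF (cat.), CH2Cl2, 0 °C to rt; evaporate, use crude
Reagents that add atoms: oxalyl chloride, ClC(=O)C(=O)Cl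
Why: Acid chloride formation through the chloroiminium (Vilsmeier-type) activator under conditions that do not isomerize the triene.

Step 8
Reactants: 7 tert-butyl N-[(1R,5R)-5-hydroxy-2-oxo-5-[2-(trimethylsilyl)ethynyl]cyclohexyl]carbamate; 12 (2E,4E,6E)-8-methylnona-2,4,6-trienoyl chloride
Product: 14 (2E,4E,6E)-N-[(1R,5R)-5-hydroxy-2-oxo-5-[2-(trimethylsilyl)ethynyl]cyclohexyl]-8-methylnona-2,4,6-trienamide, via ammonium trifluoroacetate 13 (not isolated)
Conditions: CF3CO2H/CH2Cl2 1:4, 0 °C; evaporate; then 12, NaHCO3, CH2Cl2/H2O, 0 °C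
Reagents that add atoms: none
Why: Acidolysis of the tert-butyl carbamate followed by Schotten–Baumann acylation of the ammonium salt; the amine is acylated much faster than the hindered tertiary alcohol, and the silylalkyne and tertiary propargylic alcohol should tolerate cold trifluoroacetic acid.

Step 9
Reactants: 14 (2E,4E,6E)-N-[(1R,5R)-5-hydroxy-2-oxo-5-[2-(trimethylsilyl)ethynyl]cyclohexyl]-8-methylnona-2,4,6-trienamide
Product: 15 (2E,4E,6E)-N-[(3R)-3-hydroxy-6-oxo-3-[2-(trimethylsilyl)ethynyl]cyclohexa-1,4-dien-1-yl]-8-methylnona-2,4,6-trienamide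
Conditions: 2-iodoxybenzoic acid (IBX, 3.5 equiv), 4-methoxypyridine N-oxide (3.5 equiv), DMSO, rt
Reagents that add atoms: none
Why: IBX dehydrogenation of a ketone (single-electron oxidation of the enol) should install C2=C3 and C5=C6 in turn; the quaternary C4 blocks aromatization, C2 is erased and C4 remains the only stereocentre.

Step 10
Reactants: 15 (2E,4E,6E)-N-[(3R)-3-hydroxy-6-oxo-3-[2-(trimethylsilyl)ethynyl]cyclohexa-1,4-dien-1-yl]-8-methylnona-2,4,6-trienamide
Product: 16 (2E,4E,6E)-N-[(1S,5R,6R)-5-hydroxy-2-oxo-5-[2-(trimethylsilyl)ethynyl]-7-oxabicyclo[4.1.0]hept-3-en-3-yl]-8-methylnona-2,4,6-trienamide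
Conditions: t-BuOOH (2 equiv, in decane), DBU (1.0 equiv), CH2Cl2, −10 °C
Reagents that add atoms: tert-butyl hydroperoxide, CC(C)(C)OO
Why: Weitz–Scheffer epoxidation: tert-butylperoxide adds to C5 of the unsubstituted enone arm (C3 is deactivated by the amide nitrogen on C2), and the free C4 hydroxyl guides it by hydrogen bonding to its own face, so the oxirane (C5 and C6 set together) should form syn to the hydroxyl.

Step 11
Reactants: 16 (2E,4E,6E)-N-[(1S,5R,6R)-5-hydroxy-2-oxo-5-[2-(trimethylsilyl)ethynyl]-7-oxabicyclo[4.1.0]hept-3-en-3-yl]-8-methylnona-2,4,6-trienamide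
Product: 17 (2E,4E,6E)-N-[(1S,5R,6R)-5-ethynyl-5-hydroxy-2-oxo-7-oxabicyclo[4.1.0]hept-3-en-3-yl]-8-methylnona-2,4,6-trienamide
Conditions: Bu4NF (1.2 equiv), AcOH (1.5 equiv), THF, 0 °C
Reagents that add atoms: none
Why: Fluoride-induced protodesilylation of the alkynylsilane, buffered with acetic acid so that the epoxy ketone is not exposed to free base.

Step 12
Reactants: 17 (2E,4E,6E)-N-[(1S,5R,6R)-5-ethynyl-5-hydroxy-2-oxo-7-oxabicyclo[4.1.0]hept-3-en-3-yl]-8-methylnona-2,4,6-trienamide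
Product: 18 (2E,4E,6E)-N-[(1S,5R,6R)-5-hydroxy-2-oxo-5-[(E)-2-(tributylstannyl)ethenyl]-7-oxabicyclo[4.1.0]hept-3-en-3-yl]-8-methylnona-2,4,6-trienamide
Conditions: Bu3SnH (1.2 equiv), PdCl2(PPh3)2 (3 mol %), THF, 0 °C
Reagents that add atoms: tributyltin hydride, CCCC[SnH](CCCC)CCCC
Why: Palladium-catalysed syn-hydrostannylation of a terminal alkyne: the hindered tertiary propargylic centre steers tin to the terminal carbon and syn addition fixes the E geometry; the alkyne should react far faster than the enone or the trienamide.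

Step 13
Reactants: 19 cyclopentane-1,3-dione
Product: 20 2-(hydroxyimino)cyclopentane-1,3-dione
Conditions: NaNO2, aq HCl, 0 °C
Reagents that add atoms: sodium nitrite, [Na+].[O-]N=O
Why: Nitrosation of the enolized 1,3-diketone at C2 and tautomerization to the oxime.

Step 14
Reactants: 20 2-(hydroxyimino)cyclopentane-1,3-dione
Product: 21 2-amino-3-hydroxycyclopent-2-en-1-one hydrochloride
Conditions: H2 (1 atm), Pd/C (10 wt %), HCl, EtOH, rt
Reagents that add atoms: hydrogen chloride, Cl
Why: Catalytic hydrogenation of the α-oximino dione to the amine, held as the hydrochloride of its enol tautomer so that it cannot self-condense.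

Step 15
Reactants: 22 glutaconaldehyde potassium salt [potassium (1E,3E)-5-oxopenta-1,3-dien-1-olate]
Product: 23 (2E,4E)-5-bromopenta-2,4-dienal
Conditions: Ph3PBr2 (1.1 equiv), CH2Cl2, 0 °C to rt
Reagents that add atoms: dibromotriphenylphosphorane, BrP(Br)(c1ccccc1)(c1ccccc1)c1ccccc1
Why: Deoxybromination of the vinylogous carboxylate oxygen through an O-phosphonium intermediate and addition–elimination of bromide, with equilibration to the all-E bromodienal.

Step 16
Reactants: 23 (2E,4E)-5-bromopenta-2,4-dienal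
Product: 24 (2E,4E)-5-bromopenta-2,4-dienoic acid
Conditions: NaClO2, NaH2PO4, 2-methylbut-2-ene, t-BuOH/H2O, 0 °C to rt
Reagents that add atoms: sodium chlorite, [Na+].[O-]Cl=O
Why: Pinnick oxidation of the aldehyde; the alkene scavenger removes hypochlorous acid so the bromodiene is left intact.

Step 17
Reactants: 24 (2E,4E)-5-bromopenta-2,4-dienoic acid; 21 2-amino-3-hydroxycyclopent-2-en-1-one hydrochloride
Product: 26 (2E,4E)-5-bromo-N-(2-hydroxy-5-oxocyclopent-1-en-1-yl)penta-2,4-dienamide, via bromodienoyl chloride 25 (not isolated)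
Conditions: (COCl)2, DMF (cat.), CH2Cl2, 0 °C; evaporate; then 21, Et3N (2.2 equiv), CH2Cl2, 0 °C
Reagents that add atoms: none
Why: Acid chloride formation and N-acylation of the 2-amino-1,3-dione; any O-acylated enol ester should pass its acyl group on to nitrogen.

Step 18
Reactants: 18 (2E,4E,6E)-N-[(1S,5R,6R)-5-hydroxy-2-oxo-5-[(E)-2-(tributylstannyl)ethenyl]-7-oxabicyclo[4.1.0]hept-3-en-3-yl]-8-methylnona-2,4,6-trienamide; 26 (2E,4E)-5-bromo-N-(2-hydroxy-5-oxocyclopent-1-en-1-yl)penta-2,4-dienamide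
Product: 27 Manumycin G, (2E,4E,6E)-N-[(1S,5S,6R)-5-hydroxy-5-[(1E,3E,5E)-7-[(2-hydroxy-5-oxocyclopent-1-en-1-yl)amino]-7-oxohepta-1,3,5-trien-1-yl]-2-oxo-7-oxabicyclo[4.1.0]hept-3-en-3-yl]-8-methylnona-2,4,6-trienamide
Conditions: Pd2(dba)3 (5 mol %), AsPh3 (20 mol %), DMF, rt to 40 °C, dark
Reagents that add atoms: none
Why: Stille coupling of the vinylstannane with the vinyl bromide joins C2′ to C3′ with retention of both alkene geometries under neutral conditions that the epoxyquinol, both amides and the enol should tolerate.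

**Compound list**

1 | tert-butyl N-[(3R)-2-oxooxolan-3-yl]carbamate (N-Boc-D-homoserine lactone) | CC(C)(C)OC(=O)N[C@@H]1CCOC1=O | starting material
2 | tert-butyl N-[(1R)-3-hydroxy-1-(1-hydroxycyclopropyl)propyl]carbamate | CC(C)(C)OC(=O)N[C@H](CCO)C1(O)CC1 | intermediate
3 | tert-butyl N-[(7R)-5-oxo-4-oxaspiro[2.4]heptan-7-yl]carbamate | CC(C)(C)OC(=O)N[C@@H]1CC(=O)OC12CC2 | intermediate
4 | tert-butyl N-[(1R)-1-(1-hydroxycyclopropyl)-3-oxo-5-(trimethylsilyl)pent-4-yn-1-yl]carbamate | CC(C)(C)OC(=O)N[C@H](CC(=O)C#C[Si](C)(C)C)C1(O)CC1 | intermediate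
5 | ethyl{1-[(1R)-1-[(tert-butoxycarbonyl)amino]-3-oxo-5-(trimethylsilyl)pent-4-yn-1-yl]cyclopropan-1-olato}zinc | CC(C)(C)OC(=O)N[C@H](CC(=O)C#C[Si](C)(C)C)C1(O[Zn]CC)CC1 | intermediate
6 | ethyl{(4R)-4-[(tert-butoxycarbonyl)amino]-3,6-dioxo-8-(trimethylsilyl)oct-7-yn-1-yl}zinc | CC(C)(C)OC(=O)N[C@H](CC(=O)C#C[Si](C)(C)C)C(=O)CC[Zn]CC | intermediate
7 | tert-butyl N-[(1R,5R)-5-hydroxy-2-oxo-5-[2-(trimethylsilyl)ethynyl]cyclohexyl]carbamate | CC(C)(C)OC(=O)N[C@@H]1C[C@@](O)(C#C[Si](C)(C)C)CCC1=O | intermediate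
8 | (E)-4-methylpent-2-enal | CC(C)/C=C/C=O | starting material
9 | triethyl 4-phosphonocrotonate | CCOC(=O)/C=C/CP(=O)(OCC)OCC | starting material
10 | ethyl (2E,4E,6E)-8-methylnona-2,4,6-trienoate | CCOC(=O)/C=C/C=C/C=C/C(C)C | intermediate
11 | (2E,4E,6E)-8-methylnona-2,4,6-trienoic acid | OC(=O)/C=C/C=C/C=C/C(C)C | intermediate
12 | (2E,4E,6E)-8-methylnona-2,4,6-trienoyl chloride | ClC(=O)/C=C/C=C/C=C/C(C)C | intermediate
13 | (1R,5R)-5-hydroxy-2-oxo-5-[2-(trimethylsilyl)ethynyl]cyclohexan-1-aminium trifluoroacetate | [NH3+][C@@H]1C[C@@](O)(C#C[Si](C)(C)C)CCC1=O.[O-]C(=O)C(F)(F)F | intermediate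
14 | (2E,4E,6E)-N-[(1R,5R)-5-hydroxy-2-oxo-5-[2-(trimethylsilyl)ethynyl]cyclohexyl]-8-methylnona-2,4,6-trienamide | CC(C)/C=C/C=C/C=C/C(=O)N[C@@H]1C[C@@](O)(C#C[Si](C)(C)C)CCC1=O | intermediate
15 | (2E,4E,6E)-N-[(3R)-3-hydroxy-6-oxo-3-[2-(trimethylsilyl)ethynyl]cyclohexa-1,4-dien-1-yl]-8-methylnona-2,4,6-trienamide | CC(C)/C=C/C=C/C=C/C(=O)NC1=C[C@@](O)(C#C[Si](C)(C)C)C=CC1=O | intermediate
16 | (2E,4E,6E)-N-[(1S,5R,6R)-5-hydroxy-2-oxo-5-[2-(trimethylsilyl)ethynyl]-7-oxabicyclo[4.1.0]hept-3-en-3-yl]-8-methylnona-2,4,6-trienamide | CC(C)/C=C/C=C/C=C/C(=O)NC1=C[C@@](O)(C#C[Si](C)(C)C)[C@@H]2O[C@@H]2C1=O | intermediate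
17 | (2E,4E,6E)-N-[(1S,5R,6R)-5-ethynyl-5-hydroxy-2-oxo-7-oxabicyclo[4.1.0]hept-3-en-3-yl]-8-methylnona-2,4,6-trienamide | CC(C)/C=C/C=C/C=C/C(=O)NC1=C[C@@](O)(C#C)[C@@H]2O[C@@H]2C1=O | intermediate
18 | (2E,4E,6E)-N-[(1S,5R,6R)-5-hydroxy-2-oxo-5-[(E)-2-(tributylstannyl)ethenyl]-7-oxabicyclo[4.1.0]hept-3-en-3-yl]-8-methylnona-2,4,6-trienamide | CC(C)/C=C/C=C/C=C/C(=O)NC1=C[C@@](O)(/C=C/[Sn](CCCC)(CCCC)CCCC)[C@@H]2O[C@@H]2C1=O | intermediate
19 | cyclopentane-1,3-dione | O=C1CCC(=O)C1 | starting material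
20 | 2-(hydroxyimino)cyclopentane-1,3-dione | ON=C1C(=O)CCC1=O | intermediate
21 | 2-amino-3-hydroxycyclopent-2-en-1-one hydrochloride | Cl.NC1=C(O)CCC1=O | intermediate
22 | glutaconaldehyde potassium salt | [K+].[O-]/C=C/C=C/C=O | starting material
23 | (2E,4E)-5-bromopenta-2,4-dienal | Br/C=C/C=C/C=O | intermediate
24 | (2E,4E)-5-bromopenta-2,4-dienoic acid | OC(=O)/C=C/C=C/Br | intermediate
25 | (2E,4E)-5-bromopenta-2,4-dienoyl chloride | ClC(=O)/C=C/C=C/Br | intermediate
26 | (2E,4E)-5-bromo-N-(2-hydroxy-5-oxocyclopent-1-en-1-yl)penta-2,4-dienamide | Br/C=C/C=C/C(=O)NC1=C(O)CCC1=O | intermediate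
27 | Manumycin G | CC(C)/C=C/C=C/C=C/C(=O)NC1=C[C@@](O)(/C=C/C=C/C=C/C(=O)NC2=C(O)CCC2=O)[C@@H]2O[C@@H]2C1=O | target

**Summary**

Total step count: 18. Longest linear sequence: 10 steps (steps 1–4, 8–12 and 18, from 1).

**Steps most likely to fail**

Step 4. The zinc cyclopropoxide may not open, or the homoenolate may be protonated or enolized instead of adding to C4, and the 1,3-induction from C2 may be low. If only the sense of induction is wrong, the enantiomeric lactone corrects it. If the closure itself fails, the fallback buys ring A as an arene; it sets out from acid chloride 12 and comes back at stannane 18. Acylation of 2,5-dimethoxyaniline with 12 (pyridine, CH2Cl2) should give (2E,4E,6E)-N-(2,5-dimethoxyphenyl)-8-methylnona-2,4,6-trienamide F1. Oxidation with PhI(OAc)2 in methanol should give the quinone monoketal (2E,4E,6E)-N-(6,6-dimethoxy-3-oxocyclohexa-1,4-dien-1-yl)-8-methylnona-2,4,6-trienamide F2. Weitz–Scheffer epoxidation of its free enone arm (t-BuOOH, NaOH, toluene, with the cinchona-derived quaternary ammonium phase-transfer catalyst of the pseudoenantiomeric series that delivers this oxirane) should give (2E,4E,6E)-N-[(1R,6S)-5,5-dimethoxy-2-oxo-7-oxabicyclo[4.1.0]hept-3-en-4-yl]-8-methylnona-2,4,6-trienamide F3. (E)-2-(Tributylstannyl)vinyllithium (from (E)-1,2-bis(tributylstannyl)ethene and n-BuLi, 2.2 equiv, THF, −78 °C) should add to the ketone anti to the oxirane oxygen, which places the new hydroxyl syn to it, to give (2E,4E,6E)-N-[(1S,5R,6R)-5-hydroxy-2,2-dimethoxy-5-[(E)-2-(tributylstannyl)ethenyl]-7-oxabicyclo[4.1.0]hept-3-en-3-yl]-8-methylnona-2,4,6-trienamide F4. Mild hydrolysis of the dimethyl ketal (aqueous oxalic acid or acidic clay, CH2Cl2) then gives 18.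

Step 9. The second dehydrogenation may stall at the mono-enone, or the oxidant may attack the trienamide. The fallback replaces the one-pot oxidation by two Saegusa–Ito sequences; it sets out from 14 and comes back at 15.
- Soft enolization (Me3SiOTf, Et3N, CH2Cl2, 0 °C) should give (2E,4E,6E)-8-methyl-N-[(5R)-2,5-bis(trimethylsilyloxy)-5-[2-(trimethylsilyl)ethynyl]cyclohex-1-en-1-yl]nona-2,4,6-trienamide F5.
- Pd(OAc)2 in MeCN should give the enamide enone (2E,4E,6E)-8-methyl-N-[(3R)-6-oxo-3-(trimethylsilyloxy)-3-[2-(trimethylsilyl)ethynyl]cyclohex-1-en-1-yl]nona-2,4,6-trienamide F6.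
- Kinetic deprotonation at C6 (LiHMDS, Me3SiCl, THF, −78 °C) should give the cross-conjugated silyl dienol ether (2E,4E,6E)-N-[(3R)-3,6-bis(trimethylsilyloxy)-3-[2-(trimethylsilyl)ethynyl]cyclohexa-1,5-dien-1-yl]-8-methylnona-2,4,6-trienamide F7.
- A second treatment with Pd(OAc)2 should give the dienone (2E,4E,6E)-8-methyl-N-[(3R)-6-oxo-3-(trimethylsilyloxy)-3-[2-(trimethylsilyl)ethynyl]cyclohexa-1,4-dien-1-yl]nona-2,4,6-trienamide F8.
- Citric acid in methanol removes the tertiary silyl ether and gives 15.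

Step 1. Chelation of titanium by the magnesium carbamate may stop the ligand exchange, and lactone enolization could erode C2. The fallback builds the cyclopropanol by Simmons–Smith chemistry; it sets out from 1 and comes back at 2.
- MeLi (2.2 equiv, THF, −78 °C) should open the lactone to tert-butyl N-[(3R)-1-hydroxy-4-oxopentan-3-yl]carbamate F9.
- LiHMDS (3.3 equiv) with Me3SiCl at −78 °C should give the kinetic enol ether on the methyl side, because the carbamate anion shields C3–H: tert-butyl N-[(3R)-1,4-bis(trimethylsilyloxy)pent-4-en-3-yl]carbamate F10.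
- Cyclopropanation with Et2Zn and CH2I2 (CH2Cl2, 0 °C) should give tert-butyl N-[(1R)-3-(trimethylsilyloxy)-1-[1-(trimethylsilyloxy)cyclopropyl]propyl]carbamate F11.
- K2CO3 in methanol then gives 2.

Further compounds
F1 | step 4 | (2E,4E,6E)-N-(2,5-dimethoxyphenyl)-8-methylnona-2,4,6-trienamide | COc1ccc(OC)c(NC(=O)/C=C/C=C/C=C/C(C)C)c1
F2 | step 4 | (2E,4E,6E)-N-(6,6-dimethoxy-3-oxocyclohexa-1,4-dien-1-yl)-8-methylnona-2,4,6-trienamide | COC1(OC)C=CC(=O)C=C1NC(=O)/C=C/C=C/C=C/C(C)C
F3 | step 4 | (2E,4E,6E)-N-[(1R,6S)-5,5-dimethoxy-2-oxo-7-oxabicyclo[4.1.0]hept-3-en-4-yl]-8-methylnona-2,4,6-trienamide | CC(C)/C=C/C=C/C=C/C(=O)NC1=CC(=O)[C@@H]2O[C@@H]2C1(OC)OC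
F4 | step 4 | (2E,4E,6E)-N-[(1S,5R,6R)-5-hydroxy-2,2-dimethoxy-5-[(E)-2-(tributylstannyl)ethenyl]-7-oxabicyclo[4.1.0]hept-3-en-3-yl]-8-methylnona-2,4,6-trienamide | CC(C)/C=C/C=C/C=C/C(=O)NC1=C[C@@](O)(/C=C/[Sn](CCCC)(CCCC)CCCC)[C@@H]2O[C@@H]2C1(OC)OC
F5 | step 9 | (2E,4E,6E)-8-methyl-N-[(5R)-2,5-bis(trimethylsilyloxy)-5-[2-(trimethylsilyl)ethynyl]cyclohex-1-en-1-yl]nona-2,4,6-trienamide | CC(C)/C=C/C=C/C=C/C(=O)NC1=C(O[Si](C)(C)C)CC[C@](O[Si](C)(C)C)(C#C[Si](C)(C)C)C1
F6 | step 9 | (2E,4E,6E)-8-methyl-N-[(3R)-6-oxo-3-(trimethylsilyloxy)-3-[2-(trimethylsilyl)ethynyl]cyclohex-1-en-1-yl]nona-2,4,6-trienamide | CC(C)/C=C/C=C/C=C/C(=O)NC1=C[C@@](O[Si](C)(C)C)(C#C[Si](C)(C)C)CCC1=O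
F7 | step 9 | (2E,4E,6E)-N-[(3R)-3,6-bis(trimethylsilyloxy)-3-[2-(trimethylsilyl)ethynyl]cyclohexa-1,5-dien-1-yl]-8-methylnona-2,4,6-trienamide | CC(C)/C=C/C=C/C=C/C(=O)NC1=C[C@@](O[Si](C)(C)C)(C#C[Si](C)(C)C)CC=C1O[Si](C)(C)C
F8 | step 9 | (2E,4E,6E)-8-methyl-N-[(3R)-6-oxo-3-(trimethylsilyloxy)-3-[2-(trimethylsilyl)ethynyl]cyclohexa-1,4-dien-1-yl]nona-2,4,6-trienamide | CC(C)/C=C/C=C/C=C/C(=O)NC1=C[C@@](O[Si](C)(C)C)(C#C[Si](C)(C)C)C=CC1=O
F9 | step 1 | tert-butyl N-[(3R)-1-hydroxy-4-oxopentan-3-yl]carbamate | CC(C)(C)OC(=O)N[C@H](CCO)C(C)=O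
F10 | step 1 | tert-butyl N-[(3R)-1,4-bis(trimethylsilyloxy)pent-4-en-3-yl]carbamate | CC(C)(C)OC(=O)N[C@H](CCO[Si](C)(C)C)C(=C)O[Si](C)(C)C
F11 | step 1 | tert-butyl N-[(1R)-3-(trimethylsilyloxy)-1-[1-(trimethylsilyloxy)cyclopropyl]propyl]carbamate | CC(C)(C)OC(=O)N[C@H](CCO[Si](C)(C)C)C1(O[Si](C)(C)C)CC1
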